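**Retrosynthetic overview**

1. The tertiary allylic alcohol with its exocyclic methylene is traced back to an epoxy aldehyde (Wharton transposition) and that to a tetrasubstituted cyclohexenylmethanol (Sharpless epoxidation); the bond between the linker CH2 and the ring sp2 carbon is then cut (B-alkyl Suzuki–Miyaura) into a 6-vinyl-1,2-dioxane ester and a cyclohexenyl triflate.
2. The strategy rests on the 1,2-dioxane ring: its atoms C3H(O)–C4H2–C5H2–C6(CH3)(O), together with the linker CH2 on C6, are C6 to C2 of geraniol. Taking out one H2O2 (bonds O–C6 and O–C3) leaves an acyclic epoxy mesylate in which C6 is the tertiary carbon of a Sharpless epoxide and C3 a crotylboration carbinol.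
3. Each peroxide carbon is thus configured on its own and the two are joined by H2O2 with two inversions. The propanoate arm travels as a but-3-en-2-yl group and the linker as a silylated glycol, from which geraniol C1 is cut out later.
4. Ring order: geraniol oxirane, then the 1,2-dioxane (key step), then attachment of the preformed cyclohexene, then a transient oxirane on that ring, opened in the last step.

Key step: step 6

Remark on the chemistry: (−)-Ipc2BOMe is the reagent made from (+)-α-pinene, and its crotylboranes are taken to add to the Si face of an unbranched aldehyde. L-(+)-tartrate is taken to epoxidise the cyclohexenylmethanol on the same face of the C=C–CH2OH unit as it does in geraniol.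

**Route**

Step 1
Reactants: 1 geraniol
Product: 2 (2S,3S)-2,3-epoxygeraniol
Conditions: Ti(OiPr)4 (5 mol%), L-(+)-diethyl tartrate (6 mol%), t-BuOOH, 4 Å MS, CH2Cl2, −20 °C
Reagents that add atoms: tert-butyl hydroperoxide, CC(C)(C)OO
Why: Sharpless asymmetric epoxidation touches only the allylic 2,3-alkene, and L-(+)-tartrate should deliver oxygen to the face that gives the (2S,3S) epoxide, which fixes the carbon that becomes the quaternary peroxide carbon C6.

Step 2
Reactants: 2 (2S,3S)-2,3-epoxygeraniol
Product: 3 epoxygeranyl TBS ether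
Conditions: TBSCl, imidazole, CH2Cl2, 0 °C to rt
Reagents that add atoms: tert-butyldimethylsilyl chloride, CC(C)(C)[Si](C)(C)Cl
Why: Routine silylation of the primary alcohol gives an ether that is stable to ozone, base and neutral peroxide chemistry and that later deactivates the adjacent oxirane carbon inductively.

Step 3
Reactants: 3 epoxygeranyl TBS ether
Product: 5 epoxy aldehyde, via secondary ozonide 4 (not isolated)
Conditions: O3, CH2Cl2, −78 °C; then PPh3, −78 °C to rt
Reagents that add atoms: ozone, [O-][O+]=O
Why: Ozonolysis with reductive work-up cleaves the only remaining alkene to the aldehyde and acetone, the oxirane and silyl ether being inert to ozone.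

Step 4
Reactants: 5 epoxy aldehyde + 6 cis-2-butene
Product: 11 syn homoallylic alcohol, via (Z)-crotylpotassium 7 (not isolated), via potassium crotyl(methoxy)diisopinocampheylborate 8 (not isolated), via (Z)-crotyldiisopinocampheylborane 9 (not isolated), via diisopinocampheylborinate of the adduct 10 (not isolated)
Conditions: 6 (excess), KOtBu, n-BuLi, THF, −78 to −45 °C; (−)-Ipc2BOMe, −78 °C; BF3·OEt2 (slightly less than the borate), −78 °C; then 5, −78 °C; NaOH, H2O2, 0 °C to rt
Reagents that add atoms: none
Why: Brown asymmetric crotylboration passes through a closed chair transition state, so the Z crotyl geometry gives the syn methyl/hydroxyl pair and the isopinocampheyl groups from (+)-α-pinene direct the reagent to the Si face of the aldehyde to give the (3R,4R) isomer, while a slight deficit of BF3·OEt2 leaves no free Lewis acid to open the oxirane.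

Step 5
Reactants: 11 syn homoallylic alcohol
Product: 12 epoxy mesylate
Conditions: MsCl, Et3N, CH2Cl2, −20 to 0 °C
Reagents that add atoms: methanesulfonyl chloride, CS(=O)(=O)Cl
Why: O-Sulfonylation keeps the carbinol configuration and turns C3 into an SN2 electrophile, and the basic medium with prompt use of 11 suppresses 5-exo attack of the free hydroxyl on the oxirane.

Step 6
Reactants: 12 epoxy mesylate
Product: 14 3,6-cis 1,2-dioxane with butenyl group and silylated glycol arm, via tertiary hydroperoxide 13 (not isolated)
Conditions: H2O2 (anhydrous, in Et2O, excess), MoO2(acac)2 (10 mol%), Et2O, 0 °C to rt; water wash, solvent exchange without purification; then KOtBu (1.0 equiv), 18-crown-6, toluene, 0 °C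
Reagents that add atoms: hydrogen peroxide, OO
Why: The peroxo-molybdenum species activates the oxirane as a Lewis acid and H2O2 attacks the tertiary carbon C6 anti to the departing oxygen in a borderline SN2 opening to give hydroperoxide 13; one equivalent of KOtBu then ionises only the OOH group and the peroxy anion displaces the C3 mesylate, so one H2O2 molecule supplies both ring oxygens. The closest known reaction types are the molybdenum-catalysed perhydrolysis of trisubstituted epoxides at the more substituted carbon with inversion and the intramolecular alkylation of a hydroperoxide by a secondary sulfonate to form a 1,2-dioxane. The 1,2-dioxane ring is closed in the 6-exo-tet mode. C6 is set by inversion of the oxirane carbon made in step 1 and C3 by inversion of the carbinol carbon made in step 4, so the cis relation of the C3 butenyl group and the C6 glycol arm comes from two stereospecific displacements on separately configured centres and not from a conformational preference of the ring. The step needs attack at the tertiary and not the secondary oxirane carbon, which the cation-stabilising substitution at C6 and the inductive deactivation of the other carbon by its CH2OTBS group secure, and it needs alkylation through OOH in preference to the neighbouring secondary OH (also a six-ring closure) or E2 toward the allylic hydrogen, which the acidity gap between OOH and OH and the high nucleophilicity but low basicity of the α-effect peroxy anion secure.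

Step 7
Reactants: 14 3,6-cis 1,2-dioxane
Product: 16 α-methyl aldehyde, via secondary ozonide 15 (not isolated)
Conditions: O3, CH2Cl2, −78 °C; then PPh3 (1.05 equiv), −78 to 0 °C
Reagents that add atoms: ozone, [O-][O+]=O
Why: Ozonolysis cleaves the terminal vinyl group while the dialkyl peroxide is inert to ozone and is reduced by PPh3 far more slowly than the ozonide, and the crude aldehyde is carried on at once to limit epimerisation and β-elimination of the peroxide.

Step 8
Reactants: 16 α-methyl aldehyde
Product: 17 carboxylic acid
Conditions: NaClO2, NaH2PO4, 2-methyl-2-butene, t-BuOH/H2O, 0 °C to rt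
Reagents that add atoms: sodium chlorite, [Na+].[O-]Cl=O
Why: Pinnick oxidation works in a buffered, nearly neutral medium, so the α-stereocentre and the O–O bond are not disturbed and the hypochlorous acid formed is trapped by the alkene scavenger.

Step 9
Reactants: 17 carboxylic acid
Product: 18 methyl ester
Conditions: Me3SiCHN2, toluene/MeOH, 0 °C
Reagents that add atoms: trimethylsilyldiazomethane, C[Si](C)(C)C=[N+]=[N-]
Why: Esterification with the diazoalkane proceeds without base, so the enolisable β-peroxy ester is formed without risk of retro-oxa-Michael opening.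

Step 10
Reactants: 18 methyl ester
Product: 19 diol
Conditions: HF·pyridine, pyridine, THF, 0 °C to rt
Reagents that add atoms: none
Why: Buffered fluoride cleavage of the primary silyl ether frees the 1,2-diol under non-basic conditions that the ester and the peroxide tolerate.

Step 11
Reactants: 19 diol
Product: 20 dioxane ester aldehyde
Conditions: NaIO4, THF/pH 7 buffer, 0 °C to rt
Reagents that add atoms: none
Why: Periodate glycol cleavage removes the terminal carbon (geraniol C1) as formaldehyde and leaves a non-enolisable aldehyde on the quaternary C6, whose configuration is not involved.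

Step 12
Reactants: 20 dioxane ester aldehyde
Product: 21 6-vinyl dioxane ester
Conditions: Ph3PCH3Br, KN(SiMe3)2 (slight deficit), THF, 0 °C; then 20, −78 to 0 °C
Reagents that add atoms: methyltriphenylphosphonium bromide, [Br-].C[P+](c1ccccc1)(c1ccccc1)c1ccccc1
Why: Wittig methylenation of the reactive α-alkoxy aldehyde should be fast at low temperature, and using the base in deficit leaves no amide to enolise the β-peroxy ester.

Step 13
Reactants: 22 2,2-dimethylcyclohexanone
Product: 23 β-keto ester
Conditions: NaH, (MeO)2CO, THF, reflux; then aq. HCl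
Reagents that add atoms: dimethyl carbonate, COC(=O)OC
Why: Claisen-type C-acylation can occur only at the single enolisable α-carbon and is driven by formation of the stabilised β-keto ester enolate.

Step 14
Reactants: 23 β-keto ester
Product: 24 enol triflate ester
Conditions: NaH, Et2O, 0 °C; then Tf2O, 0 °C to rt
Reagents that add atoms: trifluoromethanesulfonic anhydride, O=S(=O)(OS(=O)(=O)C(F)(F)F)C(F)(F)F
Why: O-Triflation of the sodium enolate gives the tetrasubstituted enol triflate as the only possible regioisomer.

Step 15
Reactants: 24 enol triflate ester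
Product: 25 hydroxymethyl enol triflate
Conditions: iBu2AlH (2.5 equiv), CH2Cl2, −78 to 0 °C
Reagents that add atoms: none
Why: iBu2AlH reduces the conjugated ester to the allylic alcohol by 1,2-addition at low temperature, conditions under which enol triflates persist.

Step 16
Reactants: 25 hydroxymethyl enol triflate
Product: 26 silyloxymethyl cyclohexenyl triflate
Conditions: TBSCl, imidazole, DMF, rt
Reagents that add atoms: tert-butyldimethylsilyl chloride, CC(C)(C)[Si](C)(C)Cl
Why: Silylation masks the allylic alcohol so that it cannot interfere with the basic palladium coupling.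

Step 17
Reactants: 21 6-vinyl dioxane ester + 26 silyloxymethyl cyclohexenyl triflate
Product: 28 coupled dioxane and cyclohexene, via B-alkyl-9-BBN 27 (not isolated)
Conditions: 9-BBN, THF, 0 °C to rt; then 26, PdCl2(dppf) (10 mol%), AsPh3, Cs2CO3, DMF/H2O, rt
Reagents that add atoms: none
Why: 9-BBN adds anti-Markovnikov to the vinyl group (boron ends γ to the peroxide oxygen, so no β-elimination), and the B-alkyl Suzuki–Miyaura coupling with the enol triflate under zerovalent palladium at room temperature forms the linker CH2–C(sp2) bond without touching any stereocentre.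

Step 18
Reactants: 28 coupled dioxane and cyclohexene
Product: 29 tetrasubstituted allylic alcohol
Conditions: HF·pyridine, pyridine, THF, 0 °C
Reagents that add atoms: none
Why: Buffered fluoride removes the primary allylic silyl ether without base, sparing the β-peroxy ester.

Step 19
Reactants: 29 tetrasubstituted allylic alcohol
Product: 30 epoxy alcohol
Conditions: Ti(OiPr)4 (1.0 equiv), L-(+)-diisopropyl tartrate (1.2 equiv), t-BuOOH, 4 Å MS, CH2Cl2, −20 °C
Reagents that add atoms: tert-butyl hydroperoxide, CC(C)(C)OO
Why: Sharpless asymmetric epoxidation under reagent control with L-(+)-tartrate should deliver oxygen to the same face of the C=C–CH2OH unit as in step 1, which sets the future carbinol carbon as (S), and a full equivalent of the titanium–tartrate complex is used because the alkene is tetrasubstituted.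

Step 20
Reactants: 30 epoxy alcohol
Product: 31 epoxy aldehyde
Conditions: Pr4N[RuO4] (5 mol%), N-methylmorpholine N-oxide, 4 Å MS, CH2Cl2, rt
Reagents that add atoms: none
Why: Ley–Griffith oxidation converts the primary alcohol to the non-enolisable epoxy aldehyde under neutral conditions that leave the acid-sensitive oxirane and the O–O bond intact.

Step 21
Reactants: 31 epoxy aldehyde
Product: 33 target CNP0255906.1, via epoxy hydrazone 32 (not isolated)
Conditions: N2H4·H2O (2–3 equiv), AcOH (cat.), MeOH, 0 °C to rt
Reagents that add atoms: none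
Why: In the Wharton transposition the hydrazone of the α,β-epoxy aldehyde opens the oxirane and loses N2 to give the exocyclic methylene and the tertiary alcohol, and because the C–O bond at the carbinol carbon is never broken its (S) configuration from step 19 is kept.

**Compound list**

1 | geraniol, (2E)-3,7-dimethylocta-2,6-dien-1-ol | CC(C)=CCC/C(C)=C/CO | starting material
2 | (2S,3S)-2,3-epoxygeraniol | CC(C)=CCC[C@]1(C)O[C@H]1CO | intermediate
3 | (2S,3S)-2,3-epoxygeranyl tert-butyldimethylsilyl ether | CC(C)=CCC[C@]1(C)O[C@H]1CO[Si](C)(C)C(C)(C)C | intermediate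
4 | secondary ozonide of 3 (3,3-dimethyl-1,2,4-trioxolane on the former 6,7-alkene, epimers at the acetal carbon) | CC1(C)OOC(CC[C@]2(C)O[C@H]2CO[Si](C)(C)C(C)(C)C)O1 | intermediate
5 | 3-[(2S,3S)-3-(tert-butyldimethylsilyloxymethyl)-2-methyloxiran-2-yl]propanal | O=CCC[C@]1(C)O[C@H]1CO[Si](C)(C)C(C)(C)C | intermediate
6 | cis-2-butene | C/C=C\C | starting material
7 | (Z)-crotylpotassium | C/C=C\[CH2-].[K+] | intermediate
8 | potassium (Z)-but-2-enyl(methoxy)bis(isopinocampheyl)borate, isopinocampheyl groups from (+)-α-pinene | C/C=C\C[B-](OC)([C@@H]1C[C@@H]2C[C@H]([C@H]1C)C2(C)C)[C@@H]1C[C@@H]2C[C@H]([C@H]1C)C2(C)C.[K+] | intermediate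
9 | (Z)-crotyldiisopinocampheylborane, from (−)-Ipc2BOMe | C/C=C\CB([C@@H]1C[C@@H]2C[C@H]([C@H]1C)C2(C)C)[C@@H]1C[C@@H]2C[C@H]([C@H]1C)C2(C)C | intermediate
10 | diisopinocampheylborinate of alcohol 11 | C=C[C@@H](C)[C@H](OB([C@@H]1C[C@@H]2C[C@H]([C@H]1C)C2(C)C)[C@@H]1C[C@@H]2C[C@H]([C@H]1C)C2(C)C)CC[C@]1(C)O[C@H]1CO[Si](C)(C)C(C)(C)C | intermediate
11 | (3R,4R)-6-[(2S,3S)-3-(tert-butyldimethylsilyloxymethyl)-2-methyloxiran-2-yl]-3-methylhex-1-en-4-ol (syn) | C=C[C@@H](C)[C@H](O)CC[C@]1(C)O[C@H]1CO[Si](C)(C)C(C)(C)C | intermediate
12 | methanesulfonate of 11, (3R,4R) retained | C=C[C@@H](C)[C@H](OS(C)(=O)=O)CC[C@]1(C)O[C@H]1CO[Si](C)(C)C(C)(C)C | intermediate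
13 | (2S,3R,6R,7R)-1-(tert-butyldimethylsilyloxy)-3-hydroperoxy-2-hydroxy-3,7-dimethylnon-8-en-6-yl methanesulfonate | C=C[C@@H](C)[C@H](OS(C)(=O)=O)CC[C@@](C)(OO)[C@@H](O)CO[Si](C)(C)C(C)(C)C | intermediate
14 | (1S)-2-(tert-butyldimethylsilyloxy)-1-[(3R,6S)-6-[(2R)-but-3-en-2-yl]-3-methyl-1,2-dioxan-3-yl]ethan-1-ol (butenyl group and glycol arm cis) | C=C[C@@H](C)[C@@H]1CC[C@](C)([C@@H](O)CO[Si](C)(C)C(C)(C)C)OO1 | intermediate
15 | secondary ozonide of 14 (1,2,4-trioxolan-3-yl in place of the vinyl group, epimers at the acetal carbon) | C1OOC(O1)[C@@H](C)[C@@H]2CC[C@](C)([C@@H](O)CO[Si](C)(C)C(C)(C)C)OO2 | intermediate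
16 | (2S)-2-[(3S,6R)-6-[(1S)-2-(tert-butyldimethylsilyloxy)-1-hydroxyethyl]-6-methyl-1,2-dioxan-3-yl]propanal | O=C[C@@H](C)[C@@H]1CC[C@](C)([C@@H](O)CO[Si](C)(C)C(C)(C)C)OO1 | intermediate
17 | (2S)-2-[(3S,6R)-6-[(1S)-2-(tert-butyldimethylsilyloxy)-1-hydroxyethyl]-6-methyl-1,2-dioxan-3-yl]propanoic acid | OC(=O)[C@@H](C)[C@@H]1CC[C@](C)([C@@H](O)CO[Si](C)(C)C(C)(C)C)OO1 | intermediate
18 | methyl ester of 17 | COC(=O)[C@@H](C)[C@@H]1CC[C@](C)([C@@H](O)CO[Si](C)(C)C(C)(C)C)OO1 | intermediate
19 | methyl (2S)-2-[(3S,6R)-6-[(1S)-1,2-dihydroxyethyl]-6-methyl-1,2-dioxan-3-yl]propanoate | COC(=O)[C@@H](C)[C@@H]1CC[C@](C)([C@@H](O)CO)OO1 | intermediate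
20 | methyl (2S)-2-[(3S,6R)-6-formyl-6-methyl-1,2-dioxan-3-yl]propanoate | COC(=O)[C@@H](C)[C@@H]1CC[C@](C)(C=O)OO1 | intermediate
21 | methyl (2S)-2-[(3S,6R)-6-ethenyl-6-methyl-1,2-dioxan-3-yl]propanoate | COC(=O)[C@@H](C)[C@@H]1CC[C@](C)(C=C)OO1 | intermediate
22 | 2,2-dimethylcyclohexanone | CC1(C)CCCCC1=O | starting material
23 | methyl 3,3-dimethyl-2-oxocyclohexane-1-carboxylate (racemic, enolisable) | COC(=O)C1CCCC(C)(C)C1=O | intermediate
24 | methyl 3,3-dimethyl-2-(trifluoromethylsulfonyloxy)cyclohex-1-ene-1-carboxylate | COC(=O)C1=C(OS(=O)(=O)C(F)(F)F)C(C)(C)CCC1 | intermediate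
25 | 2-(hydroxymethyl)-6,6-dimethylcyclohex-1-en-1-yl trifluoromethanesulfonate | OCC1=C(OS(=O)(=O)C(F)(F)F)C(C)(C)CCC1 | intermediate
26 | 2-(tert-butyldimethylsilyloxymethyl)-6,6-dimethylcyclohex-1-en-1-yl trifluoromethanesulfonate | CC1(C)CCCC(CO[Si](C)(C)C(C)(C)C)=C1OS(=O)(=O)C(F)(F)F | intermediate
27 | methyl (2S)-2-[(3S,6S)-6-[2-(9-borabicyclo[3.3.1]nonan-9-yl)ethyl]-6-methyl-1,2-dioxan-3-yl]propanoate (geometry at C6 as in 21; the descriptor changes by priority only) | COC(=O)[C@@H](C)[C@@H]1CC[C@](C)(CCB2C3CCCC2CCC3)OO1 | intermediate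
28 | methyl (2S)-2-[(3S,6S)-6-[2-[2-(tert-butyldimethylsilyloxymethyl)-6,6-dimethylcyclohex-1-en-1-yl]ethyl]-6-methyl-1,2-dioxan-3-yl]propanoate (geometry at C6 as in 21) | COC(=O)[C@@H](C)[C@@H]1CC[C@](C)(CCC2=C(CO[Si](C)(C)C(C)(C)C)CCCC2(C)C)OO1 | intermediate
29 | methyl (2S)-2-[(3S,6S)-6-[2-[2-(hydroxymethyl)-6,6-dimethylcyclohex-1-en-1-yl]ethyl]-6-methyl-1,2-dioxan-3-yl]propanoate (geometry at C6 as in 21) | COC(=O)[C@@H](C)[C@@H]1CC[C@](C)(CCC2=C(CO)CCCC2(C)C)OO1 | intermediate
30 | methyl (2S)-2-[(3S,6R)-6-[2-[(1S,6S)-6-(hydroxymethyl)-2,2-dimethyl-7-oxabicyclo[4.1.0]heptan-1-yl]ethyl]-6-methyl-1,2-dioxan-3-yl]propanoate | COC(=O)[C@@H](C)[C@@H]1CC[C@](C)(CC[C@@]23O[C@]2(CO)CCCC3(C)C)OO1 | intermediate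
31 | methyl (2S)-2-[(3S,6R)-6-[2-[(1S,6R)-6-formyl-2,2-dimethyl-7-oxabicyclo[4.1.0]heptan-1-yl]ethyl]-6-methyl-1,2-dioxan-3-yl]propanoate (same geometry as 30) | COC(=O)[C@@H](C)[C@@H]1CC[C@](C)(CC[C@@]23O[C@]2(C=O)CCCC3(C)C)OO1 | intermediate
32 | hydrazone of 31 (C=N geometry not defined) | COC(=O)[C@@H](C)[C@@H]1CC[C@](C)(CC[C@@]23O[C@]2(C=NN)CCCC3(C)C)OO1 | intermediate
33 | methyl (2S)-2-[(3S,6R)-6-[2-[(1S)-1-hydroxy-2,2-dimethyl-6-methylidenecyclohexyl]ethyl]-6-methyl-1,2-dioxan-3-yl]propanoate, CNP0255906.1 | C=C1CCCC(C)(C)[C@@]1(O)CC[C@@]1(C)CC[C@@H]([C@H](C)C(=O)OC)OO1 | target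

**Step count**

Total: 21 steps. Longest linear sequence: 17 steps (steps 1–12 and 17–21, from geraniol). The triflate arm is 4 steps (13–16).

**Steps most likely to fail**

Step 6. The intermolecular opening may proceed with partial ionisation at the tertiary oxirane carbon, so that inversion at C6 is not clean, or may be slow. After base is added, E2 at the β-branched secondary mesylate or C–C fragmentation of the β-hydroxy hydroperoxide may outrun the 6-exo displacement. The fallback reverses the order of the two C–O bond formations and sets out from mesylate 12. Displacement of the sulfonate by 2-methoxyprop-2-yl hydroperoxide with CsOH in DMF (SN2, inversion at C3) should give the mixed peroxyketal F1. Aqueous AcOH releases the secondary hydroperoxy epoxide F2. Catalytic camphorsulfonic acid in CH2Cl2 then lets the hydroperoxide open the oxirane intramolecularly at its tertiary carbon (6-exo, inversion at C6). This comes back to the route at dioxane 14, and no β-hydroxy hydroperoxide ever meets base.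

Step 17. Oxidative addition and transmetallation at the hindered tetrasubstituted enol triflate may be slow. Protodeboronation, triflate hydrolysis, base-induced retro-oxa-Michael opening of the β-peroxy ester or insertion of palladium into the O–O bond could then compete. The fallback sets out from aldehyde 20 and triflate 26. Ohira–Bestmann homologation of 20 (dimethyl 1-diazo-2-oxopropylphosphonate, K2CO3, MeOH, 0 °C) should give the terminal alkyne F3. Sonogashira coupling of F3 with 26 (Pd(PPh3)4, CuI, iPr2NH, rt) should give the enyne F4. Diimide (2-nitrobenzenesulfonylhydrazide, Et3N) then saturates the alkyne but not the tetrasubstituted alkene or the peroxide. This comes back to the route at 28.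

Step 21. Hydrazone formation at the neopentyl-like aldehyde may be sluggish, giving time for hydrazinolysis of the methyl ester or reduction of the peroxide. The fragmentation itself may also divert to over-reduced products. The fallback sets out from epoxy alcohol 30 and replaces the ionic transposition by a radical one. 1,1'-Thiocarbonyldiimidazole should give the thiocarbonylimidazolide F5. Bu3SnH with Et3B and air at room temperature then generates the oxiranylcarbinyl radical, which opens by C–O cleavage to the tertiary alkoxyl radical. Hydrogen transfer from a high concentration of stannane gives the allylic alcohol, and the sequence comes back to the route at target 33.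

**Further compounds**

F1 | step 6 | mixed peroxyketal: 2-methoxyprop-2-yl peroxide at C3 (inverted) of the epoxy silyl ether | C=C[C@@H](C)[C@@H](OOC(C)(C)OC)CC[C@]1(C)O[C@H]1CO[Si](C)(C)C(C)(C)C
F2 | step 6 | secondary hydroperoxy epoxide | C=C[C@@H](C)[C@@H](OO)CC[C@]1(C)O[C@H]1CO[Si](C)(C)C(C)(C)C
F3 | step 17 | methyl (2S)-2-[(3S,6R)-6-ethynyl-6-methyl-1,2-dioxan-3-yl]propanoate | COC(=O)[C@@H](C)[C@@H]1CC[C@](C)(C#C)OO1
F4 | step 17 | enyne from F3 and 26 | COC(=O)[C@@H](C)[C@@H]1CC[C@](C)(C#CC2=C(CO[Si](C)(C)C(C)(C)C)CCCC2(C)C)OO1
F5 | step 21 | O-alkyl imidazole-1-carbothioate of epoxy alcohol 30 | COC(=O)[C@@H](C)[C@@H]1CC[C@](C)(CC[C@@]23O[C@]2(COC(=S)n4ccnc4)CCCC3(C)C)OO1
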